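**Plan** (labdane numbering: ring A = C1–C5 + C10, ring B = C5–C10, side chain C11–C16)

1. Retrosynthesis: (a) C7=C8 with H-9 ⇒ 7-hydroxy-Δ8 allylic alcohol ⇒ 7-oxo-Δ8 enone; (b) ring A opened at C3–C4 together with the C2–O bond ⇒ monocyclic ring-B enone with an allyl group (C1–C3) on C10 and an isopropenyl group (C4) on C5; (c) C9–C11 ⇒ ketone + side-chain alkyllithium; (d) C10–C1 and C10–CH3 ⇒ (S)-carvone.
2. Forward: ring B is the carvone ring from the start; C10 is made quaternary (methyl, then allyl); the side chain is added and the enone transposed; ring A is closed last by an acid-induced cation–olefin cyclisation; acetylation, Luche reduction and reductive allylic transposition complete ring B.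
3. Enabling feature: in ring A the gem-dimethyl carbon C4 sits on ring-fusion carbon C5, and the oxygenated C2 lies 1,3 to both quaternary carbons C4 and C10. C4 with its two methyls is therefore a protonated isopropenyl group, and C1–C2–C3 is an allyl group on C10; joining C3 to the C4 cation (6-endo) places the charge on C2, whose axial face is blocked by the syn-axial methyls on C4 and C10.
4. Stereochemistry: C5 from (S)-carvone; C10 by allylation anti to the isopropenyl group; the trans ring fusion follows from these two centres; C2 by equatorial formate capture in the key step; C9 by Luche reduction, Mitsunobu inversion and suprafacial hydrogen delivery from a diazene; C13 from (R)-3-methylglutaric acid monomethyl ester.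

Key step: step 9

Remark: compound 1 is taken as a purchasable half-ester (it also arises in one step by enzymatic desymmetrisation of dimethyl 3-methylglutarate); where a centre is destroyed later (C-6 of 8, C-1 of 12) both epimers are carried on.

**Step 1**
Reactants: 1 (3R)-5-methoxy-3-methyl-5-oxopentanoic acid
Product: 2 methyl (3R)-5-hydroxy-3-methylpentanoate
Conditions: BH3·SMe2, THF, 0 → 23 °C; then H2O
Reagents that add atoms: none
Why: Borane reduces the free acid through its acyloxyborane much faster than the methyl ester (chemoselective borane reduction), so the two ends of the glutarate are differentiated without touching the stereocentre.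

**Step 2**
Reactants: 2 methyl (3R)-5-hydroxy-3-methylpentanoate
Product: 3 methyl (3R)-5-{[tert-butyl(dimethyl)silyl]oxy}-3-methylpentanoate
Conditions: t-BuMe2SiCl, imidazole, CH2Cl2, 0 → 23 °C
Reagents that add atoms: tert-butyldimethylsilyl chloride, CC(C)(C)[Si](C)(C)Cl
Why: Imidazole-promoted silylation of the primary alcohol traps the hydroxy ester before it can lactonise and gives an ether that should survive t-BuLi and chromium oxidation but is shed in formic acid in step 9.

**Step 3**
Reactants: 3 methyl (3R)-5-{[tert-butyl(dimethyl)silyl]oxy}-3-methylpentanoate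
Product: 4 (3S)-5-{[tert-butyl(dimethyl)silyl]oxy}-3-methylpentan-1-ol
Conditions: (i-Bu)2AlH (2.5 equiv), CH2Cl2, −78 → 0 °C; then aq. KNaC4H4O6
Reagents that add atoms: none
Why: Exhaustive hydride reduction of the ester to the primary alcohol; the silyl ether and the stereocentre are inert (the descriptor changes only through priorities).

**Step 4**
Reactants: 4 (3S)-5-{[tert-butyl(dimethyl)silyl]oxy}-3-methylpentan-1-ol
Product: 5 tert-butyl{[(3R)-5-iodo-3-methylpentyl]oxy}dimethylsilane
Conditions: I2, PPh3, imidazole, CH2Cl2, 0 → 23 °C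
Reagents that add atoms: iodine, II
Why: Appel-type iodination through the alkoxyphosphonium iodide (SN2 at a primary carbon) gives the precursor for iodine–lithium exchange.

**Step 5**
Reactants: 6 (S)-(+)-carvone
Product: 8 (5S,6R)-2,6-dimethyl-5-(prop-1-en-2-yl)cyclohex-2-en-1-one, via lithium dienolate 7 (not isolated)
Conditions: LiN(i-Pr)2, THF, −78 °C; then MeI, −78 → 0 °C
Reagents that add atoms: iodomethane, CI
Why: Kinetic deprotonation at the alpha-prime CH2 (the future C10) gives the cross-conjugated dienolate, which is C-methylated (enolate alkylation); the configuration of the new centre does not matter because it is re-enolised in step 6.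

**Step 6**
Reactants: 8 (5S,6R)-2,6-dimethyl-5-(prop-1-en-2-yl)cyclohex-2-en-1-one
Product: 10 (5R,6R)-2,6-dimethyl-6-(prop-2-en-1-yl)-5-(prop-1-en-2-yl)cyclohex-2-en-1-one, via lithium dienolate 9 (not isolated)
Conditions: LiN(i-Pr)2, THF, −78 → 0 °C; then allyl bromide, DMPU, −78 → 23 °C
Reagents that add atoms: allyl bromide, C=CCBr
Why: The tetrasubstituted dienolate should be allylated on the face opposite the neighbouring isopropenyl group, which sits pseudoaxial to avoid allylic strain (diastereoselective enolate alkylation); this sets quaternary C10 with allyl trans and methyl cis to isopropenyl.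

**Step 7**
Reactants: 5 tert-butyl{[(3R)-5-iodo-3-methylpentyl]oxy}dimethylsilane; 10 (5R,6R)-2,6-dimethyl-6-(prop-2-en-1-yl)-5-(prop-1-en-2-yl)cyclohex-2-en-1-one
Product: 12 (1R,5R,6R)-1-[(3S)-5-{[tert-butyl(dimethyl)silyl]oxy}-3-methylpentyl]-2,6-dimethyl-6-(prop-2-en-1-yl)-5-(prop-1-en-2-yl)cyclohex-2-en-1-ol, via alkyllithium 11 (not isolated)
Conditions: 5, t-BuLi (2 equiv), Et2O/pentane, −78 °C; then 10, −78 → −20 °C; then aq. NH4Cl
Reagents that add atoms: none
Why: Iodine–lithium exchange gives the primary alkyllithium, which adds 1,2 to the enone carbonyl (no alpha-hydrogen on the quaternary side, so enolisation is limited); the carbinol configuration is erased in step 8.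

**Step 8**
Reactants: 12 (1R,5R,6R)-1-[(3S)-5-{[tert-butyl(dimethyl)silyl]oxy}-3-methylpentyl]-2,6-dimethyl-6-(prop-2-en-1-yl)-5-(prop-1-en-2-yl)cyclohex-2-en-1-ol
Product: 13 (4R,5R)-3-[(3S)-5-{[tert-butyl(dimethyl)silyl]oxy}-3-methylpentyl]-2,4-dimethyl-4-(prop-2-en-1-yl)-5-(prop-1-en-2-yl)cyclohex-2-en-1-one
Conditions: [C5H5NH][CrO3Cl] (pyridinium chlorochromate), 4 Å molecular sieves, CH2Cl2, 23 °C
Reagents that add atoms: pyridinium chlorochromate, [O-][Cr](=O)(=O)Cl.c1cc[nH+]cc1
Why: Babler–Dauben oxidative transposition: the hexavalent chromium ester of the tertiary allylic alcohol shifts [3,3] to the unhindered C7 and is oxidised there, giving the transposed enone with the side chain on C9.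

**Step 9**
Reactants: 13 (4R,5R)-3-[(3S)-5-{[tert-butyl(dimethyl)silyl]oxy}-3-methylpentyl]-2,4-dimethyl-4-(prop-2-en-1-yl)-5-(prop-1-en-2-yl)cyclohex-2-en-1-one
Product: 16 (4aR,6R,8aR)-6-hydroxy-4-[(3S)-5-hydroxy-3-methylpentyl]-3,4a,8,8-tetramethyl-4a,5,6,7,8,8a-hexahydronaphthalen-2(1H)-one, via tertiary carbocation 14 (not isolated), via bis-formate 15 (not isolated)
Conditions: HCO2H (98%), 40 °C; then K2CO3, MeOH, 23 °C
Reagents that add atoms: formic acid, OC=O
Why: Markovnikov protonation of the isopropenyl group gives tertiary cation 14 (C4 now carrying both methyls); the terminal carbon C3 of the allyl group on the neighbouring quaternary C10 attacks it through a chair transition state while formic acid captures the charge developing at C2, the silyl ether is formolysed in the same medium, and K2CO3/MeOH then cleaves the two formates of 15. The closest known reaction type is the acid-induced cation–olefin cyclisation of 1,6-dienes with a vinyl terminator and carboxylate capture (formolysis-type polyene cyclisation). Ring A is closed in the 6-endo-trig mode at the allyl group (C3–C4 bond formed, C2–O bond formed by anti addition), ring B serving only as the template. The only new stereocentre, C2, is controlled by the chair transition state and by the two syn-axial methyl groups on C4 and C10, which block the axial face so that formate should enter equatorially; the trans ring fusion follows from the trans-diequatorial allyl/isopropenyl pair set in step 6. The step needs protonation of the 1,1-disubstituted alkene in preference to the allyl and enone alkenes, and cyclisation that outruns proton loss toward C5; the first is secured by cation stability (tertiary against secondary) and by the electron-poor enone, the second by reversible tertiary formate formation, which funnels material to the secondary ester, and by quaternary C10, which rules out enolisation or aromatisation of ring B.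

**Step 10**
Reactants: 16 (4aR,6R,8aR)-6-hydroxy-4-[(3S)-5-hydroxy-3-methylpentyl]-3,4a,8,8-tetramethyl-4a,5,6,7,8,8a-hexahydronaphthalen-2(1H)-one
Product: 17 (4aR,6R,8aR)-4-[(3S)-5-acetoxy-3-methylpentyl]-3,4a,8,8-tetramethyl-2-oxo-1,2,4a,5,6,7,8,8a-octahydronaphthalen-6-yl acetate
Conditions: Ac2O, pyridine, DMAP (cat.), CH2Cl2, 23 °C
Reagents that add atoms: acetic anhydride, CC(=O)OC(C)=O
Why: DMAP-catalysed acetylation of the primary and the unhindered equatorial secondary alcohol installs both acetates of the target before the two ester-tolerant finishing steps.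

**Step 11**
Reactants: 17 (4aR,6R,8aR)-4-[(3S)-5-acetoxy-3-methylpentyl]-3,4a,8,8-tetramethyl-2-oxo-1,2,4a,5,6,7,8,8a-octahydronaphthalen-6-yl acetate
Product: 18 (2R,4aR,6R,8aR)-4-[(3S)-5-acetoxy-3-methylpentyl]-2-hydroxy-3,4a,8,8-tetramethyl-1,2,4a,5,6,7,8,8a-octahydronaphthalen-6-yl acetate
Conditions: NaBH4, CeCl3·7H2O, MeOH, −20 °C
Reagents that add atoms: none
Why: Luche 1,2-reduction: the small cerium-activated hydride should attack C7 axially, on the face of axial H-5 and away from the angular methyl, giving the pseudo-equatorial alcohol cis to the C10 methyl; the acetates survive.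

**Step 12**
Reactants: 18 (2R,4aR,6R,8aR)-4-[(3S)-5-acetoxy-3-methylpentyl]-2-hydroxy-3,4a,8,8-tetramethyl-1,2,4a,5,6,7,8,8a-octahydronaphthalen-6-yl acetate
Product: 21 (3S)-5-[(1R,4aR,7R,8aR)-7-acetoxy-2,5,5,8a-tetramethyl-1,4,4a,5,6,7,8,8a-octahydronaphthalen-1-yl]-3-methylpentyl acetate (CNP0220683.1), via allylic sulfonylhydrazine 19 (not isolated), via allylic diazene 20 (not isolated)
Conditions: 2-O2NC6H4SO2NHNH2, PPh3, EtO2CN=NCO2Et, N-methylmorpholine, −30 °C; then 23 °C
Reagents that add atoms: none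
Why: Mitsunobu displacement by the sulfonylhydrazide inverts C7, loss of sulfinic acid gives the axial monoalkyl diazene, and its retro-ene loss of N2 delivers hydrogen suprafacially to C9 on the face opposite the angular methyl while moving the alkene to C7=C8 (reductive allylic transposition); this sets C9 with the side chain equatorial.

**Compound list**

1 | (3R)-5-methoxy-3-methyl-5-oxopentanoic acid [(R)-3-methylglutaric acid monomethyl ester] | OC(=O)C[C@@H](C)CC(=O)OC | starting material
2 | methyl (3R)-5-hydroxy-3-methylpentanoate | OCC[C@@H](C)CC(=O)OC | intermediate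
3 | methyl (3R)-5-{[tert-butyl(dimethyl)silyl]oxy}-3-methylpentanoate | CC(C)(C)[Si](C)(C)OCC[C@@H](C)CC(=O)OC | intermediate
4 | (3S)-5-{[tert-butyl(dimethyl)silyl]oxy}-3-methylpentan-1-ol | CC(C)(C)[Si](C)(C)OCC[C@@H](C)CCO | intermediate
5 | tert-butyl{[(3R)-5-iodo-3-methylpentyl]oxy}dimethylsilane | CC(C)(C)[Si](C)(C)OCC[C@@H](C)CCI | intermediate
6 | (S)-(+)-carvone, (5S)-2-methyl-5-(prop-1-en-2-yl)cyclohex-2-en-1-one | CC1=CC[C@@H](CC1=O)C(C)=C | starting material
7 | lithium (3S)-6-methyl-3-(prop-1-en-2-yl)cyclohexa-1,5-dien-1-olate (not isolated) | [Li]OC1=C[C@@H](C(C)=C)CC=C1C | intermediate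
8 | (5S,6R)-2,6-dimethyl-5-(prop-1-en-2-yl)cyclohex-2-en-1-one (trans epimer drawn; the C-6 epimer is equally usable) | C[C@H]1C(=O)C(C)=CC[C@@H]1C(C)=C | intermediate
9 | lithium (3R)-2,6-dimethyl-3-(prop-1-en-2-yl)cyclohexa-1,5-dien-1-olate (not isolated) | [Li]OC1=C(C)[C@@H](C(C)=C)CC=C1C | intermediate
10 | (5R,6R)-2,6-dimethyl-6-(prop-2-en-1-yl)-5-(prop-1-en-2-yl)cyclohex-2-en-1-one (allyl trans to isopropenyl) | C=CC[C@@]1(C)C(=O)C(C)=CC[C@@H]1C(C)=C | intermediate
11 | [(3S)-5-{[tert-butyl(dimethyl)silyl]oxy}-3-methylpentyl]lithium (not isolated) | [Li]CC[C@H](C)CCO[Si](C)(C)C(C)(C)C | intermediate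
12 | (1R,5R,6R)-1-[(3S)-5-{[tert-butyl(dimethyl)silyl]oxy}-3-methylpentyl]-2,6-dimethyl-6-(prop-2-en-1-yl)-5-(prop-1-en-2-yl)cyclohex-2-en-1-ol (expected major C-1 epimer drawn; both converge in step 8) | C=CC[C@@]1(C)[C@@](O)(CC[C@H](C)CCO[Si](C)(C)C(C)(C)C)C(C)=CC[C@@H]1C(C)=C | intermediate
13 | (4R,5R)-3-[(3S)-5-{[tert-butyl(dimethyl)silyl]oxy}-3-methylpentyl]-2,4-dimethyl-4-(prop-2-en-1-yl)-5-(prop-1-en-2-yl)cyclohex-2-en-1-one | C=CC[C@@]1(C)C(CC[C@H](C)CCO[Si](C)(C)C(C)(C)C)=C(C)C(=O)C[C@@H]1C(C)=C | intermediate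
14 | propan-2-ylium cation formed from 13 by protonation of the isopropenyl CH2, all other atoms as in 13 (not isolated) | C=CC[C@@]1(C)C(CC[C@H](C)CCO[Si](C)(C)C(C)(C)C)=C(C)C(=O)C[C@@H]1[C+](C)C | intermediate
15 | (4aR,6R,8aR)-4-[(3S)-5-(formyloxy)-3-methylpentyl]-3,4a,8,8-tetramethyl-2-oxo-1,2,4a,5,6,7,8,8a-octahydronaphthalen-6-yl formate (not isolated) | O=COCC[C@@H](C)CCC1=C(C)C(=O)C[C@@H]2C(C)(C)C[C@@H](OC=O)C[C@@]12C | intermediate
16 | (4aR,6R,8aR)-6-hydroxy-4-[(3S)-5-hydroxy-3-methylpentyl]-3,4a,8,8-tetramethyl-4a,5,6,7,8,8a-hexahydronaphthalen-2(1H)-one | OCC[C@@H](C)CCC1=C(C)C(=O)C[C@@H]2C(C)(C)C[C@@H](O)C[C@@]12C | intermediate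
17 | (4aR,6R,8aR)-4-[(3S)-5-acetoxy-3-methylpentyl]-3,4a,8,8-tetramethyl-2-oxo-1,2,4a,5,6,7,8,8a-octahydronaphthalen-6-yl acetate | CC(=O)OCC[C@@H](C)CCC1=C(C)C(=O)C[C@@H]2C(C)(C)C[C@@H](OC(C)=O)C[C@@]12C | intermediate
18 | (2R,4aR,6R,8aR)-4-[(3S)-5-acetoxy-3-methylpentyl]-2-hydroxy-3,4a,8,8-tetramethyl-1,2,4a,5,6,7,8,8a-octahydronaphthalen-6-yl acetate (7-OH cis to the angular methyl) | CC(=O)OCC[C@@H](C)CCC1=C(C)[C@H](O)C[C@@H]2C(C)(C)C[C@@H](OC(C)=O)C[C@@]12C | intermediate
19 | N-[(2S,4aR,6R,8aR)-6-acetoxy-4-[(3S)-5-acetoxy-3-methylpentyl]-3,4a,8,8-tetramethyl-1,2,4a,5,6,7,8,8a-octahydronaphthalen-2-yl]-2-nitrobenzenesulfonohydrazide, alkylated at the sulfonyl-bearing nitrogen (not isolated) | CC(=O)OCC[C@@H](C)CCC1=C(C)[C@@H](N(N)S(=O)(=O)c3ccccc3[N+](=O)[O-])C[C@@H]2C(C)(C)C[C@@H](OC(C)=O)C[C@@]12C | intermediate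
20 | (2S,4aR,6R,8aR)-4-[(3S)-5-acetoxy-3-methylpentyl]-2-diazenyl-3,4a,8,8-tetramethyl-1,2,4a,5,6,7,8,8a-octahydronaphthalen-6-yl acetate (not isolated) | CC(=O)OCC[C@@H](C)CCC1=C(C)[C@@H](N=N)C[C@@H]2C(C)(C)C[C@@H](OC(C)=O)C[C@@]12C | intermediate
21 | (3S)-5-[(1R,4aR,7R,8aR)-7-acetoxy-2,5,5,8a-tetramethyl-1,4,4a,5,6,7,8,8a-octahydronaphthalen-1-yl]-3-methylpentyl acetate (CNP0220683.1) | CC(=O)OCC[C@@H](C)CC[C@@H]1C(C)=CC[C@@H]2C(C)(C)C[C@@H](OC(C)=O)C[C@@]12C | target

**Step count**

Total step count: 12. Longest linear sequence: 10 steps (steps 1–4, then 7–12).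

**Steps most likely to fail**

Step 9. The secondary cation at C2 may be reached too slowly. Proton loss from the tertiary cation toward C5 (which would scramble that centre), or elimination and hydride shift at C2, could then compete with formate capture. The fallback sets out from 8 and returns at 21; it uses a chloro-olefin annulation, in which the terminator gives a chlorine-stabilised cation and hence a ring-A ketone. Alkylation of the dienolate of 8 with 2,3-dichloroprop-1-ene should give (5R,6R)-6-(2-chloroprop-2-en-1-yl)-2,6-dimethyl-5-(prop-1-en-2-yl)cyclohex-2-en-1-one F1. Addition of 11 gives the tertiary carbinol F2, and [C5H5NH][CrO3Cl] the transposed enone F3. In 90% HCO2H at 60 °C, followed by K2CO3/MeOH, the tertiary cation closes ring A onto the chloroalkene and the chloro cation is hydrolysed, giving the 2,7-dione F4. Li/NH3 with t-BuOH then reduces the C2 ketone to the equatorial alcohol and the enone to the saturated ketone with H-9 axial, giving keto diol F5. Ac2O/pyridine gives diacetate F6. Tf2O with 2,6-di-tert-butyl-4-methylpyridine gives the more substituted enol triflate F7, and Pd(OAc)2/PPh3/n-Bu3N/HCO2H reduces it to 21.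

Step 12. The Mitsunobu displacement at the allylic carbon next to the tetrasubstituted alkene may be slow, so that elimination to a diene or decomposition of the hydrazide intervenes. The fallback runs from 18 to 21. Formic acetic anhydride in pyridine gives the allylic formate F8. With Pd(OAc)2 and n-Bu3P in dioxane at reflux, zerovalent palladium ionises the formate anti to the leaving group, CO2 is lost, and hydride passes from palladium to the more substituted allyl terminus C9 on the same face as in the diazene route, giving 21.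

Step 6. Facial selectivity may be poor, or O-allylation may compete, when the quaternary centre is formed. The fallback runs from 8 to 10. LiN(SiMe3)2 followed by allyl chloroformate gives the allyl dienyl carbonate F9. Pd2(dba)3 with a chiral phosphinooxazoline ligand, the enantiomer being chosen to reinforce the substrate bias, then effects decarboxylative allylation through the π-allylpalladium enolate, adding catalyst control to substrate control, and returns 10.

**Further compounds**

F1 | step 9 | (5R,6R)-6-(2-chloroprop-2-en-1-yl)-2,6-dimethyl-5-(prop-1-en-2-yl)cyclohex-2-en-1-one | C=C(Cl)C[C@@]1(C)C(=O)C(C)=CC[C@@H]1C(C)=C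
F2 | step 9 | (1R,5R,6R)-1-[(3S)-5-{[tert-butyl(dimethyl)silyl]oxy}-3-methylpentyl]-6-(2-chloroprop-2-en-1-yl)-2,6-dimethyl-5-(prop-1-en-2-yl)cyclohex-2-en-1-ol (C-1 epimers converge) | C=C(Cl)C[C@@]1(C)[C@@](O)(CC[C@H](C)CCO[Si](C)(C)C(C)(C)C)C(C)=CC[C@@H]1C(C)=C
F3 | step 9 | (4R,5R)-3-[(3S)-5-{[tert-butyl(dimethyl)silyl]oxy}-3-methylpentyl]-4-(2-chloroprop-2-en-1-yl)-2,4-dimethyl-5-(prop-1-en-2-yl)cyclohex-2-en-1-one | C=C(Cl)C[C@@]1(C)C(CC[C@H](C)CCO[Si](C)(C)C(C)(C)C)=C(C)C(=O)C[C@@H]1C(C)=C
F4 | step 9 | (4aR,8aR)-4-[(3S)-5-hydroxy-3-methylpentyl]-3,4a,8,8-tetramethyl-4a,5,8,8a-tetrahydronaphthalene-2,6(1H,7H)-dione | OCC[C@@H](C)CCC1=C(C)C(=O)C[C@@H]2C(C)(C)CC(=O)C[C@@]12C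
F5 | step 9 | (3R,4R,4aS,6R,8aR)-6-hydroxy-4-[(3S)-5-hydroxy-3-methylpentyl]-3,4a,8,8-tetramethyloctahydronaphthalen-2(1H)-one | OCC[C@@H](C)CC[C@@H]1[C@@H](C)C(=O)C[C@@H]2C(C)(C)C[C@@H](O)C[C@@]12C
F6 | step 9 | (3R,4R,4aS,6R,8aR)-4-[(3S)-5-acetoxy-3-methylpentyl]-3,4a,8,8-tetramethyl-2-oxodecahydronaphthalen-6-yl acetate | CC(=O)OCC[C@@H](C)CC[C@@H]1[C@@H](C)C(=O)C[C@@H]2C(C)(C)C[C@@H](OC(C)=O)C[C@@]12C
F7 | step 9 | (3S)-5-[(1S,4aR,7R,8aR)-7-acetoxy-2,5,5,8a-tetramethyl-3-{[(trifluoromethyl)sulfonyl]oxy}-1,4,4a,5,6,7,8,8a-octahydronaphthalen-1-yl]-3-methylpentyl acetate | CC(=O)OCC[C@@H](C)CC[C@@H]1C(C)=C(OS(=O)(=O)C(F)(F)F)C[C@@H]2C(C)(C)C[C@@H](OC(C)=O)C[C@@]12C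
F8 | step 12 | (2R,4aR,6R,8aR)-6-acetoxy-4-[(3S)-5-acetoxy-3-methylpentyl]-3,4a,8,8-tetramethyl-1,2,4a,5,6,7,8,8a-octahydronaphthalen-2-yl formate | CC(=O)OCC[C@@H](C)CCC1=C(C)[C@H](OC=O)C[C@@H]2C(C)(C)C[C@@H](OC(C)=O)C[C@@]12C
F9 | step 6 | allyl (3R)-2,6-dimethyl-3-(prop-1-en-2-yl)cyclohexa-1,5-dien-1-yl carbonate | C=CCOC(=O)OC1=C(C)[C@@H](C(C)=C)CC=C1C
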